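The nine-membered carbocycle is opened between its carbinol carbon and the allylic CH2 next to the (E)-C(CH3)=CH unit. This ring homoallylic alcohol is read as an aldehyde plus a 2-methylallyl nucleophile. A samarium(II) Barbier closure forms this bond, the ring and the carbinol stereocentre in one operation and leaves the E-alkene in place. Its precursor is an open-chain acetoxy aldehyde with an (E)-allylic chloride and both future formyl groups as dimethyl acetals. The chain is joined in a three-component Michael–aldol step; two antipodal 5-menthyloxyfuranones deliver the AcOCH2–CH–CH–CH(OH) and OHC–CH–C(=CH)–CHO units with their stereocentres.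

Key step: step 16

Remark: the target is treated as the open hydroxy dialdehyde as drawn; a possible lactol equilibrium of its γ-hydroxy aldehyde unit is not considered further.
Remark: both antipodes of 5-menthyloxyfuran-2(5H)-one (1 and 11) are taken as commercial; each is otherwise one step from 5-hydroxyfuran-2(5H)-one and the corresponding menthol.
Ring numbering used below (as in 28): C1 carries the side chain, C2 the OH, C3 is the allylic CH2, C4=C5 and C7=C8 are the alkenes, C9 is the CH–CHO carbon.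

Step 1
Reactants: 1 (5S)-5-(d-menthyloxy)furan-2(5H)-one; 2 5-bromo-2-methylpent-2-ene
Product: 4 (4S,5S)-5-(d-menthyloxy)-4-(4-methylpent-3-en-1-yl)dihydrofuran-2(3H)-one, via Grignard reagent 3 (not isolated)
Conditions: 2, Mg, THF; then 1, CuBr·SMe2 (10 mol %), THF, −78 °C; aq. NH4Cl
Reagents that add atoms: none
Why: Copper-catalysed conjugate addition of the Grignard reagent to the γ-alkoxybutenolide occurs anti to the menthyloxy group and so sets the future side-chain stereocentre (C4 of the lactone, S).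

Step 2
Reactants: 4
Product: 6 (4S)-4-(4-methylpent-3-en-1-yl)dihydrofuran-2(3H)-one, via hydroxy carboxylate 5 (not isolated)
Conditions: KOH, NaBH4, EtOH/H2O, 0 °C → rt; then 2 M HCl, rt
Reagents that add atoms: none
Why: Reductive transposition of the acylal: saponification releases the γ-aldehyde with loss of menthol, NaBH4 reduces it and acid lactonises the hydroxy acid, leaving the stereocentre untouched.

Step 3
Reactants: 7 ethyl 4-methylpent-3-enoate
Product: 8 ethyl (E)-5-hydroxy-4-methylpent-3-enoate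
Conditions: SeO2 (0.2 equiv), t-BuOOH (2 equiv), CH2Cl2, rt
Reagents that add atoms: tert-butyl hydroperoxide CC(C)(C)OO
Why: Selenium dioxide allylic oxidation (ene reaction, then [2,3]-shift) attacks the (E)-methyl group of the trisubstituted alkene and thereby fixes the E geometry of the future C4=C5 ring alkene.

Step 4
Reactants: 8
Product: 9 ethyl (E)-5-[(tert-butyldiphenylsilyl)oxy]-4-methylpent-3-enoate
Conditions: TBDPSCl, imidazole, CH2Cl2, 0 °C → rt
Reagents that add atoms: tert-butyl(chloro)diphenylsilane CC(C)(C)[Si](Cl)(c1ccccc1)c1ccccc1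
Why: Silyl ether formation; TBDPS is chosen because it should survive the acidic methanol of steps 8 and 11.

Step 5
Reactants: 9
Product: 10 (E)-5-[(tert-butyldiphenylsilyl)oxy]-4-methylpent-3-enal
Conditions: DIBAL-H (1.05 equiv), CH2Cl2, −78 °C; Rochelle salt; used at once
Reagents that add atoms: none
Why: Partial DIBAL-H reduction of the ester stops at the tetrahedral aluminate at −78 °C and should give the β,γ-unsaturated aldehyde without conjugation if it is not stored.

Step 6
Reactants: 6; 11 (5R)-5-(l-menthyloxy)furan-2(5H)-one; 10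
Product: 14 (4R,5R)-3-[(3E)-5-[(tert-butyldiphenylsilyl)oxy]-1-hydroxy-4-methylpent-3-en-1-yl]-5-(l-menthyloxy)-4-[(3R,4S)-4-(4-methylpent-3-en-1-yl)-2-oxotetrahydrofuran-3-yl]dihydrofuran-2(3H)-one (epimer mixture at C3 and at the carbinol carbon), via lithium enolate 12 (not isolated), via Michael adduct enolate 13 (not isolated)
Conditions: LDA (1.05 equiv), THF, −78 °C; 11, −78 °C; 10, −78 °C; AcOH quench
Reagents that add atoms: none
Why: Tandem Michael addition–aldol reaction: the lactone enolate adds to C4 of the butenolide anti to its own β-substituent (sets ring C1, trans) and anti to the menthyloxy group (sets ring C9), and the new enolate is trapped by the aldehyde.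

Step 7
Reactants: 14
Product: 16 (3E,4R,5R)-3-[(3E)-5-[(tert-butyldiphenylsilyl)oxy]-4-methylpent-3-en-1-ylidene]-5-(l-menthyloxy)-4-[(3R,4S)-4-(4-methylpent-3-en-1-yl)-2-oxotetrahydrofuran-3-yl]dihydrofuran-2(3H)-one, via mesylate 15 (not isolated)
Conditions: MsCl (1.5 equiv), Et3N (4 equiv), CH2Cl2, 0 °C → rt
Reagents that add atoms: none
Why: Mesylation and E1cB elimination should give the thermodynamically preferred (E)-alkylidene lactone (chain anti to the carbonyl), the geometry that later lies cis inside the ring.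

Step 8
Reactants: 16
Product: 17 methyl (2E,3R)-2-[(3E)-5-[(tert-butyldiphenylsilyl)oxy]-4-methylpent-3-en-1-ylidene]-4,4-dimethoxy-3-[(3R,4S)-4-(4-methylpent-3-en-1-yl)-2-oxotetrahydrofuran-3-yl]butanoate
Conditions: CSA (0.2 equiv), HC(OMe)3, MeOH, 40 °C
Reagents that add atoms: methanol CO
Why: Acid-catalysed methanolysis of the acylal (pseudo-ester) opens only the γ-alkoxylactone to methyl ester plus dimethyl acetal with loss of menthol, which makes the two lactone carbonyls chemically different.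

Step 9
Reactants: 17
Product: 18 (3R,4S)-3-[(2R,3E,6E)-8-[(tert-butyldiphenylsilyl)oxy]-3-(hydroxymethyl)-1,1-dimethoxy-7-methylocta-3,6-dien-2-yl]-4-(4-methylpent-3-en-1-yl)tetrahydrofuran-2-ol (anomer mixture)
Conditions: DIBAL-H (4.5 equiv), CH2Cl2, −78 °C; Rochelle salt
Reagents that add atoms: none
Why: Exhaustive DIBAL-H reduction needs no selectivity: the enoate gives the allylic alcohol (1,2-reduction) and the lactone stops at the lactol aluminate at −78 °C.

Step 10
Reactants: 18
Product: 19 (2E,3R)-2-[(3E)-5-[(tert-butyldiphenylsilyl)oxy]-4-methylpent-3-en-1-ylidene]-4,4-dimethoxy-3-[(3R,4S)-4-(4-methylpent-3-en-1-yl)-2-oxotetrahydrofuran-3-yl]butanal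
Conditions: TEMPO (0.2 equiv), PhI(OAc)2 (2.4 equiv), CH2Cl2, rt
Reagents that add atoms: none
Why: Oxoammonium (TEMPO) oxidation returns the lactol to the lactone and takes the allylic alcohol only to the enal, because its γ-carbon is an acetal and no lactol can form there.

Step 11
Reactants: 19
Product: 20 (3R,4S)-3-[(2R,3E,6E)-8-[(tert-butyldiphenylsilyl)oxy]-3-(dimethoxymethyl)-1,1-dimethoxy-7-methylocta-3,6-dien-2-yl]-4-(4-methylpent-3-en-1-yl)dihydrofuran-2(3H)-one
Conditions: HC(OMe)3, MeOH, PPTS, rt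
Reagents that add atoms: trimethyl orthoformate COC(OC)OC
Why: Acetalisation of the enal with orthoformate masks the second formyl group so that the later reductant meets no conjugated carbonyl; the lactone is untouched.

Step 12
Reactants: 20
Product: 22 (2R,3R,4E,7E)-2-[(2S)-1-acetoxy-6-methylhept-5-en-2-yl]-9-[(tert-butyldiphenylsilyl)oxy]-3,4-bis(dimethoxymethyl)-N-methoxy-N,8-dimethylnona-4,7-dienamide, via hydroxy Weinreb amide 21 (not isolated)
Conditions: MeNHOMe·HCl, i-PrMgCl, THF, −20 → 0 °C; then Ac2O, DMAP, 0 °C → rt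
Reagents that add atoms: N,O-dimethylhydroxylamine hydrochloride CNOC.Cl; acetic anhydride CC(=O)OC(C)=O
Why: Weinreb aminolysis of the lactone with the magnesium amide and acetylation of the liberated alkoxide in the same flask (no relactonisation) store C2 as a latent aldehyde and install the acetate.

Step 13
Reactants: 22
Product: 23 (2R,3R,4E,7E)-2-[(2S)-1-acetoxy-6-methylhept-5-en-2-yl]-9-hydroxy-3,4-bis(dimethoxymethyl)-N-methoxy-N,8-dimethylnona-4,7-dienamide
Conditions: TBAF, AcOH, THF, 0 °C → rt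
Reagents that add atoms: none
Why: Buffered fluoride desilylation frees the allylic alcohol while acetate, amide and acetals should stay intact.

Step 14
Reactants: 23
Product: 24 (2R,3R,4E,7E)-2-[(2S)-1-acetoxy-6-methylhept-5-en-2-yl]-9-chloro-3,4-bis(dimethoxymethyl)-N-methoxy-N,8-dimethylnona-4,7-dienamide
Conditions: NCS, Me2S, CH2Cl2, −20 → 0 °C
Reagents that add atoms: N-chlorosuccinimide O=C1CCC(=O)N1Cl
Why: Corey–Kim chlorination: SN2 displacement in the alkoxysulfonium salt should give the primary allylic chloride without allylic transposition or loss of the E geometry.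

Step 15
Reactants: 24
Product: 25 (2S)-2-[(2R,3R,4E,7E)-9-chloro-3,4-bis(dimethoxymethyl)-8-methyl-1-oxonona-4,7-dien-2-yl]-6-methylhept-5-en-1-yl acetate
Conditions: Cp2Zr(H)Cl (1.5 equiv), THF, rt, 20 min; quick filtration through Et3N-deactivated silica
Reagents that add atoms: none
Why: Schwartz reduction of the Weinreb amide stops at the aldehyde via the zirconated hemiaminal and should spare the acetate, the acetals and the alkenes.

Step 16
Reactants: 25
Product: 27 (2S)-2-[(1R,2S,4E,7E,9R)-8,9-bis(dimethoxymethyl)-2-hydroxy-4-methylcyclonona-4,7-dien-1-yl]-6-methylhept-5-en-1-yl acetate, via allylsamarium 26 (not isolated)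
Conditions: SmI2 (0.1 M in THF, 3 equiv), HMPA (12 equiv), THF, 0 °C, slow addition of 25 (final ca. 5 mM); aq. NH4Cl
Reagents that add atoms: none
Why: SmI2–HMPA reduces the allylic chloride by two single-electron transfers to the allylsamarium(III) species 26, which adds to the only free carbonyl, the aldehyde, through its unsubstituted α-carbon (SE2), so the (E)-trisubstituted alkene stays where it was. The closest known reaction type is the SmI2-promoted Barbier-type cyclisation of ω-formyl allylic chlorides to eight- and nine-membered cycloalkenols. The nine-membered ring closes by a 9-exo-trig attack on the C=O, the allyl unit becoming endocyclic. The new carbinol stereocentre (C2) is controlled by the adjacent C1 in a Felkin–Anh arrangement: the branched side-chain methine lies anti to the forming bond, the C1–H flanks the attack trajectory and the tether leaves from the inside position, which should deliver the (2S)-alcohol. The step needs α- over γ-regioselectivity (nine- versus seven-membered ring) and chemoselectivity for one formyl group: the bulky HMPA-solvated samarium should sit on and react through the primary allyl terminus, as the precedent indicates, and the two other formyl groups are dimethyl acetals. The non-acidic conditions also avoid the citronellal-type carbonyl-ene cyclisation of this aldehyde onto the side-chain alkene that a Lewis acid would cause.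

Step 17
Reactants: 27
Product: 28 (2S)-2-[(1R,2S,4E,7E,9R)-8,9-diformyl-2-hydroxy-4-methylcyclonona-4,7-dien-1-yl]-6-methylhept-5-en-1-yl acetate
Conditions: oxalic acid (cat.), wet silica gel, CH2Cl2, rt
Reagents that add atoms: water O
Why: Mild acid-catalysed acetal hydrolysis should unveil the enal and the α-branched aldehyde without base, so that the C9 centre and the primary acetate are retained.

Compound list
1 | (5S)-5-{[(1S,2R,5S)-2-isopropyl-5-methylcyclohexyl]oxy}furan-2(5H)-one (d-menthyloxy) | O=C1C=C[C@@H](O[C@H]2C[C@@H](C)CC[C@@H]2C(C)C)O1 | starting material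
2 | 5-bromo-2-methylpent-2-ene | CC(C)=CCCBr | starting material
3 | (4-methylpent-3-en-1-yl)magnesium bromide | CC(C)=CCC[Mg]Br | intermediate
4 | (4S,5S)-5-(d-menthyloxy)-4-(4-methylpent-3-en-1-yl)dihydrofuran-2(3H)-one | O=C1C[C@H](CCC=C(C)C)[C@@H](O[C@H]2C[C@@H](C)CC[C@@H]2C(C)C)O1 | intermediate
5 | potassium (3S)-3-(hydroxymethyl)-7-methyloct-6-enoate | OC[C@@H](CCC=C(C)C)CC(=O)[O-].[K+] | intermediate
6 | (4S)-4-(4-methylpent-3-en-1-yl)dihydrofuran-2(3H)-one | O=C1C[C@H](CCC=C(C)C)CO1 | intermediate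
7 | ethyl 4-methylpent-3-enoate | CCOC(=O)CC=C(C)C | starting material
8 | ethyl (E)-5-hydroxy-4-methylpent-3-enoate | CCOC(=O)C/C=C(\C)CO | intermediate
9 | ethyl (E)-5-[(tert-butyldiphenylsilyl)oxy]-4-methylpent-3-enoate | CCOC(=O)C/C=C(\C)CO[Si](c1ccccc1)(c1ccccc1)C(C)(C)C | intermediate
10 | (E)-5-[(tert-butyldiphenylsilyl)oxy]-4-methylpent-3-enal | O=CC/C=C(\C)CO[Si](c1ccccc1)(c1ccccc1)C(C)(C)C | intermediate
11 | (5R)-5-{[(1R,2S,5R)-2-isopropyl-5-methylcyclohexyl]oxy}furan-2(5H)-one (l-menthyloxy) | O=C1C=C[C@H](O[C@@H]2C[C@H](C)CC[C@H]2C(C)C)O1 | starting material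
12 | lithium enolate of 6 | [Li]OC1=C[C@H](CCC=C(C)C)CO1 | intermediate
13 | lithium enolate of the Michael adduct of 12 and 11 (configuration as in 14) | O=C1OC[C@@H](CCC=C(C)C)[C@@H]1[C@@H]2C=C(O[Li])O[C@H]2O[C@@H]3C[C@H](C)CC[C@H]3C(C)C | intermediate
14 | (4R,5R)-3-[(3E)-5-[(tert-butyldiphenylsilyl)oxy]-1-hydroxy-4-methylpent-3-en-1-yl]-5-(l-menthyloxy)-4-[(3R,4S)-4-(4-methylpent-3-en-1-yl)-2-oxotetrahydrofuran-3-yl]dihydrofuran-2(3H)-one (epimer mixture at C3 and carbinol) | O=C1OC[C@@H](CCC=C(C)C)[C@@H]1[C@@H]2C(C(O)C/C=C(\C)CO[Si](c3ccccc3)(c4ccccc4)C(C)(C)C)C(=O)O[C@H]2O[C@@H]5C[C@H](C)CC[C@H]5C(C)C | intermediate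
15 | methanesulfonate of 14 | O=C1OC[C@@H](CCC=C(C)C)[C@@H]1[C@@H]2C(C(OS(C)(=O)=O)C/C=C(\C)CO[Si](c3ccccc3)(c4ccccc4)C(C)(C)C)C(=O)O[C@H]2O[C@@H]5C[C@H](C)CC[C@H]5C(C)C | intermediate
16 | (3E,4R,5R)-3-[(3E)-5-[(tert-butyldiphenylsilyl)oxy]-4-methylpent-3-en-1-ylidene]-5-(l-menthyloxy)-4-[(3R,4S)-4-(4-methylpent-3-en-1-yl)-2-oxotetrahydrofuran-3-yl]dihydrofuran-2(3H)-one | O=C1OC[C@@H](CCC=C(C)C)[C@@H]1[C@@H]2/C(=C\C/C=C(\C)CO[Si](c3ccccc3)(c4ccccc4)C(C)(C)C)C(=O)O[C@H]2O[C@@H]5C[C@H](C)CC[C@H]5C(C)C | intermediate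
17 | methyl (2E,3R)-2-[(3E)-5-[(tert-butyldiphenylsilyl)oxy]-4-methylpent-3-en-1-ylidene]-4,4-dimethoxy-3-[(3R,4S)-4-(4-methylpent-3-en-1-yl)-2-oxotetrahydrofuran-3-yl]butanoate | O=C1OC[C@@H](CCC=C(C)C)[C@@H]1[C@@H](C(OC)OC)/C(=C\C/C=C(\C)CO[Si](c2ccccc2)(c3ccccc3)C(C)(C)C)C(=O)OC | intermediate
18 | (3R,4S)-3-[(2R,3E,6E)-8-[(tert-butyldiphenylsilyl)oxy]-3-(hydroxymethyl)-1,1-dimethoxy-7-methylocta-3,6-dien-2-yl]-4-(4-methylpent-3-en-1-yl)tetrahydrofuran-2-ol (anomer mixture) | OC1OC[C@@H](CCC=C(C)C)[C@@H]1[C@@H](C(OC)OC)/C(=C\C/C=C(\C)CO[Si](c2ccccc2)(c3ccccc3)C(C)(C)C)CO | intermediate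
19 | (2E,3R)-2-[(3E)-5-[(tert-butyldiphenylsilyl)oxy]-4-methylpent-3-en-1-ylidene]-4,4-dimethoxy-3-[(3R,4S)-4-(4-methylpent-3-en-1-yl)-2-oxotetrahydrofuran-3-yl]butanal | O=C1OC[C@@H](CCC=C(C)C)[C@@H]1[C@@H](C(OC)OC)/C(=C\C/C=C(\C)CO[Si](c2ccccc2)(c3ccccc3)C(C)(C)C)C=O | intermediate
20 | (3R,4S)-3-[(2R,3E,6E)-8-[(tert-butyldiphenylsilyl)oxy]-3-(dimethoxymethyl)-1,1-dimethoxy-7-methylocta-3,6-dien-2-yl]-4-(4-methylpent-3-en-1-yl)dihydrofuran-2(3H)-one | O=C1OC[C@@H](CCC=C(C)C)[C@@H]1[C@@H](C(OC)OC)/C(=C\C/C=C(\C)CO[Si](c2ccccc2)(c3ccccc3)C(C)(C)C)C(OC)OC | intermediate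
21 | (2R,3R,4E,7E)-9-[(tert-butyldiphenylsilyl)oxy]-2-[(2S)-1-hydroxy-6-methylhept-5-en-2-yl]-3,4-bis(dimethoxymethyl)-N-methoxy-N,8-dimethylnona-4,7-dienamide | OC[C@@H](CCC=C(C)C)[C@@H](C(=O)N(C)OC)[C@@H](C(OC)OC)/C(=C\C/C=C(\C)CO[Si](c1ccccc1)(c2ccccc2)C(C)(C)C)C(OC)OC | intermediate
22 | (2R,3R,4E,7E)-2-[(2S)-1-acetoxy-6-methylhept-5-en-2-yl]-9-[(tert-butyldiphenylsilyl)oxy]-3,4-bis(dimethoxymethyl)-N-methoxy-N,8-dimethylnona-4,7-dienamide | CC(=O)OC[C@@H](CCC=C(C)C)[C@@H](C(=O)N(C)OC)[C@@H](C(OC)OC)/C(=C\C/C=C(\C)CO[Si](c1ccccc1)(c2ccccc2)C(C)(C)C)C(OC)OC | intermediate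
23 | (2R,3R,4E,7E)-2-[(2S)-1-acetoxy-6-methylhept-5-en-2-yl]-9-hydroxy-3,4-bis(dimethoxymethyl)-N-methoxy-N,8-dimethylnona-4,7-dienamide | CC(=O)OC[C@@H](CCC=C(C)C)[C@@H](C(=O)N(C)OC)[C@@H](C(OC)OC)/C(=C\C/C=C(\C)CO)C(OC)OC | intermediate
24 | (2R,3R,4E,7E)-2-[(2S)-1-acetoxy-6-methylhept-5-en-2-yl]-9-chloro-3,4-bis(dimethoxymethyl)-N-methoxy-N,8-dimethylnona-4,7-dienamide | CC(=O)OC[C@@H](CCC=C(C)C)[C@@H](C(=O)N(C)OC)[C@@H](C(OC)OC)/C(=C\C/C=C(\C)CCl)C(OC)OC | intermediate
25 | (2S)-2-[(2R,3R,4E,7E)-9-chloro-3,4-bis(dimethoxymethyl)-8-methyl-1-oxonona-4,7-dien-2-yl]-6-methylhept-5-en-1-yl acetate | CC(=O)OC[C@@H](CCC=C(C)C)[C@@H](C=O)[C@@H](C(OC)OC)/C(=C\C/C=C(\C)CCl)C(OC)OC | intermediate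
26 | allylsamarium(III) diiodide derived from 25 (Sm in place of Cl) | CC(=O)OC[C@@H](CCC=C(C)C)[C@@H](C=O)[C@@H](C(OC)OC)/C(=C\C/C=C(\C)C[Sm](I)I)C(OC)OC | intermediate
27 | (2S)-2-[(1R,2S,4E,7E,9R)-8,9-bis(dimethoxymethyl)-2-hydroxy-4-methylcyclonona-4,7-dien-1-yl]-6-methylhept-5-en-1-yl acetate | CC(=O)OC[C@@H](CCC=C(C)C)[C@H]1[C@@H](O)C/C(C)=C/C/C=C(/C(OC)OC)[C@@H]1C(OC)OC | intermediate
28 | (2S)-2-[(1R,2S,4E,7E,9R)-8,9-diformyl-2-hydroxy-4-methylcyclonona-4,7-dien-1-yl]-6-methylhept-5-en-1-yl acetate | CC(=O)OC[C@@H](CCC=C(C)C)[C@H]1[C@@H](O)C/C(C)=C/C/C=C(/C=O)[C@@H]1C=O | target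

Total step count: 17.
Longest linear sequence: 15 steps (7 to 28, steps 3–17); the lactone branch 1 → 6 adds steps 1–2.

Steps most likely to fail

Step 16. The aldehyde may be attacked on the wrong face, because the medium-ring transition state can override the Felkin preference, giving the C2 epimer or a mixture. The fallback sets the carbinol in a separate, reagent-controlled operation. It sets out from 25: the crude cyclisation mixture is oxidised with Dess–Martin periodinane/NaHCO3 to the β,γ-unsaturated ketone (2S)-2-[(1R,4E,7E,9R)-8,9-bis(dimethoxymethyl)-4-methyl-2-oxocyclonona-4,7-dien-1-yl]-6-methylhept-5-en-1-yl acetate F1. This is reduced with catecholborane and the CBS oxazaborolidine of the handedness that delivers the (2S)-alcohol (−78 °C), which comes back at 27. This fallback does not address closure through the γ-carbon (seven-membered ring), which would remain the residual risk of the step.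

Step 6. The enolisable β,γ-unsaturated aldehyde 10 may transfer a proton to the lithium enolate 13, which quenches the enolate and conjugates the aldehyde instead of giving the aldol. The fallback separates the two bond formations and makes the second one non-basic. It sets out from 6 and 11: the Michael addition is run alone and the enolate is trapped with TMSCl as the silyl ketene acetal 5-(l-menthyloxy)-4-[(3R,4S)-4-(4-methylpent-3-en-1-yl)-2-oxotetrahydrofuran-3-yl]-2-(trimethylsilyloxy)-4,5-dihydrofuran F2. A BF3·OEt2-mediated Mukaiyama aldol addition of F2 to 10 at −78 °C then comes back at 14.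

Step 15. The zirconium hydride may also attack the primary allylic chloride (reductive loss of chloride or hydrozirconation nearby) during the amide reduction. The fallback inverts the order so that the hydride never meets the chloride. It sets out from 23: Schwartz reduction (one extra equivalent for the free OH) gives the hydroxy aldehyde (2S)-2-[(2R,3R,4E,7E)-9-hydroxy-3,4-bis(dimethoxymethyl)-8-methyl-1-oxonona-4,7-dien-2-yl]-6-methylhept-5-en-1-yl acetate F3. Base-free Corey–Kim chlorination of F3 comes back at 25.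

Further compounds
F1 | step 16 | (2S)-2-[(1R,4E,7E,9R)-8,9-bis(dimethoxymethyl)-4-methyl-2-oxocyclonona-4,7-dien-1-yl]-6-methylhept-5-en-1-yl acetate | CC(=O)OC[C@@H](CCC=C(C)C)[C@H]1C(=O)C/C(C)=C/C/C=C(/C(OC)OC)[C@@H]1C(OC)OC
F2 | step 6 | 5-(l-menthyloxy)-4-[(3R,4S)-4-(4-methylpent-3-en-1-yl)-2-oxotetrahydrofuran-3-yl]-2-(trimethylsilyloxy)-4,5-dihydrofuran (configuration as in 14) | O=C1OC[C@@H](CCC=C(C)C)[C@@H]1[C@@H]2C=C(O[Si](C)(C)C)O[C@H]2O[C@@H]3C[C@H](C)CC[C@H]3C(C)C
F3 | step 15 | (2S)-2-[(2R,3R,4E,7E)-9-hydroxy-3,4-bis(dimethoxymethyl)-8-methyl-1-oxonona-4,7-dien-2-yl]-6-methylhept-5-en-1-yl acetate | CC(=O)OC[C@@H](CCC=C(C)C)[C@@H](C=O)[C@@H](C(OC)OC)/C(=C\C/C=C(\C)CO)C(OC)OC
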